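## Retrosynthetic overview

1. The target comes from double benzoylation of an epoxy diol, itself made by desilylation of a Sharpless epoxidation product; the oxirane (C1–C6) is the last ring formed.
2. The epoxidation substrate is a (cyclohexa-1,3-dienyl)methanol, obtained by base-induced opening of a spiro-oxirane on a cyclohexene.
3. The six-membered carbocycle is formed first, by ring-closing metathesis (C4=C5) of an acyclic 2-allyl oxirane.
4. That diene comes from a Weinreb amide by chloromethyl-ketone formation, allyl addition and oxirane closure.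
5. Key C–C bond (C2–C3): Evans syn-glycolate aldol of an N-methoxyacetyl oxazolidinone with acrolein, which sets C2 (S) and C3 (R).

Assumption (numbering): C1 = quaternary oxirane carbon, C2 = C–OMe, C3 = C–OBz, C4=C5, C6 = oxirane CH, C7 = CH2O; target = (1R,2S,3R,6R).

## Route

Step 1
Reactants: 1 (S)-4-benzyl-1,3-oxazolidin-2-one; 2 methoxyacetyl chloride
Product: 3 (S)-4-benzyl-3-(2-methoxyacetyl)-1,3-oxazolidin-2-one
Conditions: n-BuLi, THF, −78 °C; then 2, −78 → 0 °C
Reagents that add atoms: none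
Why: N-acylation of the lithiated oxazolidinone by the acid chloride (imide formation); no new stereocentre.

Step 2
Reactants: 3 (S)-4-benzyl-3-(2-methoxyacetyl)-1,3-oxazolidin-2-one; 4 acrolein
Product: 6 (S)-4-benzyl-3-[(2S,3R)-3-hydroxy-2-methoxypent-4-enoyl]-1,3-oxazolidin-2-one, via Z-dibutylboron enolate 5 (not isolated)
Conditions: Bu2BOTf, Et3N, CH2Cl2, −78 → 0 °C; 4, −78 → 0 °C; then pH 7 buffer, MeOH, 30% H2O2, 0 °C
Reagents that add atoms: none
Why: Evans syn-aldol: the Z-boron enolate reacts through a Zimmerman–Traxler chair in which the auxiliary's benzyl group blocks one enolate face, so the C2–C3 bond forms as the 2,3-syn adduct and C2 (S) and C3 (R) are set together.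

Step 3
Reactants: 6 (S)-4-benzyl-3-[(2S,3R)-3-hydroxy-2-methoxypent-4-enoyl]-1,3-oxazolidin-2-one
Product: 7 (2S,3R)-3-hydroxy-N,2-dimethoxy-N-methylpent-4-enamide
Conditions: MeNH(OMe)·HCl, AlMe3, CH2Cl2, −20 → 0 °C; aq. potassium sodium tartrate (KNaC4H4O6) work-up
Reagents that add atoms: N,O-dimethylhydroxylamine hydrochloride, CNOC.Cl
Why: Weinreb transamidation: the free β-hydroxyl anchors the aluminium amide, which cleaves the exocyclic imide carbonyl without epimerising C2, and the auxiliary is recovered.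

Step 4
Reactants: 7 (2S,3R)-3-hydroxy-N,2-dimethoxy-N-methylpent-4-enamide
Product: 8 (2S,3R)-3-[(tert-butyldimethylsilyl)oxy]-N,2-dimethoxy-N-methylpent-4-enamide
Conditions: TBSOTf, 2,6-lutidine, CH2Cl2, 0 °C
Reagents that add atoms: tert-butyldimethylsilyl triflate, CC(C)(C)[Si](C)(C)OS(=O)(=O)C(F)(F)F
Why: Silyl ether protection of the secondary allylic alcohol so that it survives the organometallic steps; no stereocentre is touched.

Step 5
Reactants: 8 (2S,3R)-3-[(tert-butyldimethylsilyl)oxy]-N,2-dimethoxy-N-methylpent-4-enamide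
Product: 9 (3S,4R)-4-[(tert-butyldimethylsilyl)oxy]-1-chloro-3-methoxyhex-5-en-2-one
Conditions: ICH2Cl, MeLi·LiBr (added last), THF, −78 °C; then aq. NH4Cl at −78 °C
Reagents that add atoms: chloroiodomethane, ClCI
Why: Acyl substitution of the Weinreb amide by chloromethyllithium (carbenoid homologation); the chelated tetrahedral adduct collapses only on quench, so there is no over-addition and no epimerisation of the α-methoxy centre.

Step 6
Reactants: 9 (3S,4R)-4-[(tert-butyldimethylsilyl)oxy]-1-chloro-3-methoxyhex-5-en-2-one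
Product: 11 tert-butyl{[(3R,4S)-4-methoxy-4-[2-(prop-2-en-1-yl)oxiran-2-yl]but-1-en-3-yl]oxy}dimethylsilane (both epimers at the oxirane carbon), via chlorohydrin 10 (not isolated)
Conditions: CH2=CHCH2MgBr, THF, −78 °C; aq. NH4Cl; then K2CO3, MeOH, rt
Reagents that add atoms: allylmagnesium bromide, C=CC[Mg]Br
Why: Grignard 1,2-addition to the α-chloroketone followed by intramolecular Williamson closure of the chlorohydrin; the new quaternary centre forms as an epimeric mixture that is erased in step 8.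

Step 7
Reactants: 11 tert-butyl{[(3R,4S)-4-methoxy-4-[2-(prop-2-en-1-yl)oxiran-2-yl]but-1-en-3-yl]oxy}dimethylsilane
Product: 12 tert-butyl{[(7R,8S)-8-methoxy-1-oxaspiro[2.5]oct-5-en-7-yl]oxy}dimethylsilane (both epimers at the spiro carbon)
Conditions: second-generation Grubbs catalyst RuCl2(=CHPh)(H2IMes)(PCy3) (5 mol %), CH2Cl2 (0.01 M), 40 °C
Reagents that add atoms: none
Why: Ring-closing metathesis of the two monosubstituted terminal alkenes closes the six-membered carbocycle (C4=C5) with loss of ethene; no stereocentre is touched.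

Step 8
Reactants: 12 tert-butyl{[(7R,8S)-8-methoxy-1-oxaspiro[2.5]oct-5-en-7-yl]oxy}dimethylsilane
Product: 13 [(5R,6R)-5-[(tert-butyldimethylsilyl)oxy]-6-methoxycyclohexa-1,3-dien-1-yl]methanol
Conditions: lithium 2,2,6,6-tetramethylpiperidide (LiTMP), Et2AlCl, toluene, 0 °C; aq. potassium sodium tartrate (KNaC4H4O6) work-up
Reagents that add atoms: none
Why: Base-promoted epoxide-to-allylic-alcohol isomerisation (syn β-elimination): the aluminium amide removes an allylic ring hydrogen next to the spiro carbon (more acidic than the methoxy-bearing CH), opening the oxirane to CH2OH and giving the conjugated diene, with the ring fixing the alkene geometry.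

Step 9
Reactants: 13 [(5R,6R)-5-[(tert-butyldimethylsilyl)oxy]-6-methoxycyclohexa-1,3-dien-1-yl]methanol
Product: 14 [(1R,2S,3R,6R)-3-[(tert-butyldimethylsilyl)oxy]-2-methoxy-7-oxabicyclo[4.1.0]hept-4-en-1-yl]methanol
Conditions: Ti(OiPr)4 (0.2 equiv), D-(−)-diethyl tartrate (0.24 equiv), t-BuOOH, 4 Å molecular sieves, CH2Cl2, −20 °C
Reagents that add atoms: tert-butyl hydroperoxide, CC(C)(C)OO
Why: Sharpless asymmetric epoxidation: the Ti/D-(−)-tartrate catalyst epoxidises only the alkene of the free allylic alcohol and, by reagent control, delivers oxygen to the face syn to the C2 methoxy group (L-(+)-tartrate would attack the other face), setting C1 (R) and C6 (R).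

Step 10
Reactants: 14 [(1R,2S,3R,6R)-3-[(tert-butyldimethylsilyl)oxy]-2-methoxy-7-oxabicyclo[4.1.0]hept-4-en-1-yl]methanol
Product: 15 (1R,2S,3R,6R)-1-(hydroxymethyl)-2-methoxy-7-oxabicyclo[4.1.0]hept-4-en-3-ol
Conditions: Bu4NF, AcOH (1:1), THF, 0 °C → rt
Reagents that add atoms: none
Why: Fluoride desilylation; acetic acid buffering keeps the medium near neutral so the vinyl epoxide is not opened and no Payne rearrangement occurs.

Step 11
Reactants: 15 (1R,2S,3R,6R)-1-(hydroxymethyl)-2-methoxy-7-oxabicyclo[4.1.0]hept-4-en-3-ol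
Product: 16 [(1R,2S,3R,6R)-3-(benzoyloxy)-2-methoxy-7-oxabicyclo[4.1.0]hept-4-en-1-yl]methyl benzoate
Conditions: BzCl (2.5 equiv), Et3N, DMAP (cat.), CH2Cl2, 0 °C → rt
Reagents that add atoms: benzoyl chloride, O=C(Cl)c1ccccc1
Why: DMAP-catalysed O-acylation (esterification) of the primary and the secondary allylic hydroxyl under non-acidic conditions; no stereocentre is affected and the product is the target.

## Compound list

1 | (S)-4-benzyl-1,3-oxazolidin-2-one (recovered in step 3) | O=C1N[C@@H](Cc2ccccc2)CO1 | starting material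
2 | methoxyacetyl chloride | COCC(Cl)=O | starting material
3 | (S)-4-benzyl-3-(2-methoxyacetyl)-1,3-oxazolidin-2-one | COCC(=O)N1C(=O)OC[C@@H]1Cc1ccccc1 | intermediate
4 | acrolein | C=CC=O | starting material
5 | Z-dibutylboron enolate of 3 (not isolated) | CO/C=C(\OB(CCCC)CCCC)N1C(=O)OC[C@@H]1Cc1ccccc1 | intermediate
6 | (S)-4-benzyl-3-[(2S,3R)-3-hydroxy-2-methoxypent-4-enoyl]-1,3-oxazolidin-2-one | CO[C@@H]([C@H](O)C=C)C(=O)N1C(=O)OC[C@@H]1Cc1ccccc1 | intermediate
7 | (2S,3R)-3-hydroxy-N,2-dimethoxy-N-methylpent-4-enamide | CO[C@@H]([C@H](O)C=C)C(=O)N(C)OC | intermediate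
8 | (2S,3R)-3-[(tert-butyldimethylsilyl)oxy]-N,2-dimethoxy-N-methylpent-4-enamide | CO[C@@H]([C@H](O[Si](C)(C)C(C)(C)C)C=C)C(=O)N(C)OC | intermediate
9 | (3S,4R)-4-[(tert-butyldimethylsilyl)oxy]-1-chloro-3-methoxyhex-5-en-2-one | CO[C@@H]([C@H](O[Si](C)(C)C(C)(C)C)C=C)C(=O)CCl | intermediate
10 | (5S,6R)-6-[(tert-butyldimethylsilyl)oxy]-4-(chloromethyl)-5-methoxyocta-1,7-dien-4-ol, both C4 epimers (not isolated) | CO[C@@H]([C@H](O[Si](C)(C)C(C)(C)C)C=C)C(O)(CCl)CC=C | intermediate
11 | tert-butyl{[(3R,4S)-4-methoxy-4-[2-(prop-2-en-1-yl)oxiran-2-yl]but-1-en-3-yl]oxy}dimethylsilane, both epimers at the oxirane carbon | CO[C@@H]([C@H](O[Si](C)(C)C(C)(C)C)C=C)C1(CC=C)CO1 | intermediate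
12 | tert-butyl{[(7R,8S)-8-methoxy-1-oxaspiro[2.5]oct-5-en-7-yl]oxy}dimethylsilane, both epimers at the spiro carbon | CO[C@H]1[C@H](O[Si](C)(C)C(C)(C)C)C=CCC12CO2 | intermediate
13 | [(5R,6R)-5-[(tert-butyldimethylsilyl)oxy]-6-methoxycyclohexa-1,3-dien-1-yl]methanol | CO[C@H]1[C@H](O[Si](C)(C)C(C)(C)C)C=CC=C1CO | intermediate
14 | [(1R,2S,3R,6R)-3-[(tert-butyldimethylsilyl)oxy]-2-methoxy-7-oxabicyclo[4.1.0]hept-4-en-1-yl]methanol | CO[C@H]1[C@H](O[Si](C)(C)C(C)(C)C)C=C[C@H]2O[C@]21CO | intermediate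
15 | (1R,2S,3R,6R)-1-(hydroxymethyl)-2-methoxy-7-oxabicyclo[4.1.0]hept-4-en-3-ol | CO[C@H]1[C@H](O)C=C[C@H]2O[C@]21CO | intermediate
16 | [(1R,2S,3R,6R)-3-(benzoyloxy)-2-methoxy-7-oxabicyclo[4.1.0]hept-4-en-1-yl]methyl benzoate | CO[C@H]1[C@H](OC(=O)c2ccccc2)C=C[C@H]2O[C@]21COC(=O)c1ccccc1 | target

## Step count and risks

Total step count: 11. Longest linear sequence: 11 steps (1 → 16).

The three steps most likely to fail:

Step 8 (oxirane to dienylmethanol). The amide base could attack the wrong hydrogen or metalate the oxirane CH2, and the 5,6-dioxygenated cyclohexadiene can aromatise. The fallback sets out from 12 and replaces the elimination on the oxirane by nucleophilic opening followed by dehydration. Heating 12 with CsOAc and AcOH in DMF at 80 °C opens the oxirane at its CH2 to give the tertiary alcohol [(5R,6S)-5-[(tert-butyldimethylsilyl)oxy]-1-hydroxy-6-methoxycyclohex-3-en-1-yl]methyl acetate F2. Dehydration with the Burgess reagent (toluene, 60 °C) toward the allylic ring CH2 gives the conjugated diene [(5R,6R)-5-[(tert-butyldimethylsilyl)oxy]-6-methoxycyclohexa-1,3-dien-1-yl]methyl acetate F3. Methanolysis (K2CO3, MeOH, 0 °C) then returns to the route at 13.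

Step 9 (Sharpless epoxidation of the dienol). The adjacent C2 methoxy group may oppose the catalyst (mismatched double diastereoselection), and the vinyl epoxide can be opened by the titanium Lewis acid. The fallback sets out from 13 and uses a dioxirane on the protected alcohol in place of the hydroxyl-bound titanium catalyst, with the end-game reordered. Benzoylation (BzCl, Et3N, DMAP) gives [(5R,6R)-5-[(tert-butyldimethylsilyl)oxy]-6-methoxycyclohexa-1,3-dien-1-yl]methyl benzoate F4. Shi epoxidation of the trisubstituted alkene (D-fructose-derived ketone, KHSO5 as Oxone, aq. K2CO3 buffer, MeCN/dimethoxymethane, 0 °C) gives [(1R,2S,3R,6R)-3-[(tert-butyldimethylsilyl)oxy]-2-methoxy-7-oxabicyclo[4.1.0]hept-4-en-1-yl]methyl benzoate F5. The face is assigned by analogy with 1-phenylcyclohexene, which gives the (R,R)-oxide with this ketone. Desilylation (Bu4NF, AcOH, THF) gives [(1R,2S,3R,6R)-3-hydroxy-2-methoxy-7-oxabicyclo[4.1.0]hept-4-en-1-yl]methyl benzoate F6, and benzoylation of the remaining hydroxyl returns to the route at 16.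

Step 5 (chloromethyllithium addition). The carbenoid decomposes above −78 °C, so conversion can be incomplete. The fallback sets out from 8 and builds the oxirane with a sulfur ylide instead of the carbenoid and chlorohydrin. Addition of CH2=CHCH2MgBr to 8 (THF, −78 °C, cold quench) gives the allyl ketone (5S,6R)-6-[(tert-butyldimethylsilyl)oxy]-5-methoxyocta-1,7-dien-4-one F1. Corey–Chaykovsky methylenation with dimethylsulfonium methylide (Me3S+ I−, KN(SiMe3)2, THF, −10 °C) then returns to the route at 11.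

## Further compounds

F1 | step 5 | (5S,6R)-6-[(tert-butyldimethylsilyl)oxy]-5-methoxyocta-1,7-dien-4-one | CO[C@@H]([C@H](O[Si](C)(C)C(C)(C)C)C=C)C(=O)CC=C
F2 | step 8 | [(5R,6S)-5-[(tert-butyldimethylsilyl)oxy]-1-hydroxy-6-methoxycyclohex-3-en-1-yl]methyl acetate (both C1 epimers) | CO[C@H]1[C@H](O[Si](C)(C)C(C)(C)C)C=CCC1(O)COC(C)=O
F3 | step 8 | [(5R,6R)-5-[(tert-butyldimethylsilyl)oxy]-6-methoxycyclohexa-1,3-dien-1-yl]methyl acetate | CO[C@H]1[C@H](O[Si](C)(C)C(C)(C)C)C=CC=C1COC(C)=O
F4 | step 9 | [(5R,6R)-5-[(tert-butyldimethylsilyl)oxy]-6-methoxycyclohexa-1,3-dien-1-yl]methyl benzoate | CO[C@H]1[C@H](O[Si](C)(C)C(C)(C)C)C=CC=C1COC(=O)c1ccccc1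
F5 | step 9 | [(1R,2S,3R,6R)-3-[(tert-butyldimethylsilyl)oxy]-2-methoxy-7-oxabicyclo[4.1.0]hept-4-en-1-yl]methyl benzoate | CO[C@H]1[C@H](O[Si](C)(C)C(C)(C)C)C=C[C@H]2O[C@]21COC(=O)c1ccccc1
F6 | step 9 | [(1R,2S,3R,6R)-3-hydroxy-2-methoxy-7-oxabicyclo[4.1.0]hept-4-en-1-yl]methyl benzoate | CO[C@H]1[C@H](O)C=C[C@H]2O[C@]21COC(=O)c1ccccc1
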